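**Plan**
1. The difficulty lies in two contra-thermodynamic Z-enoates (CH3 cis to C=O) joined through a labile 2-(acyloxymethyl)acrylate. Acyl activation of angelic acid leaks to tiglate, and nucleophiles scramble the central alkene by SN2'.
2. The retrosynthesis cuts two bonds in one operation: the central C2=C3 double bond and the angelate O–CH2 bond (an alkyl–O bond, not an acyl–O bond). This leaves angelate anion, acetaldehyde and a 2-phosphonoacrylate. Further cuts are C=CH2 (iminium CH2), P–C and the bromoacetate ester.
3. Enabling feature: C2 of the central but-2-enoate carries the CH2–O(acyl) carbon (oxygen β to the ester C=O, an oxa-Michael retron), the ester carbonyl and the ethylidene carbon (an olefination retron). The carbanion formed in the Michael step is therefore itself the olefination reagent.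
4. Forward, the chain grows from the aryl end: cinnamyl alcohol → bromoacetate → phosphonoacetate → 2-phosphonoacrylate → three-component union with potassium angelate and acetaldehyde.
5. Geometry: the E-cinnamyl and Z-angelate alkenes are bought and never disturbed. The central Z alkene comes from kinetic control by the P(O)(OPh)2 group.

Key step: step 4

Remark: the target has no stereocentre and is achiral, so "single enantiomer" is read as the single geometrical isomer (Z,Z,E) of the SMILES string; 1 and 9 are taken as commercial.

Step 1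
Reactants: 1 (E)-3-(3,4-dimethoxyphenyl)prop-2-en-1-ol (3,4-dimethoxycinnamyl alcohol); 2 bromoacetyl bromide
Product: 3 (E)-3-(3,4-dimethoxyphenyl)allyl 2-bromoacetate
Conditions: pyridine (1.2 equiv), CH2Cl2, −20 → 0 °C
Reagents that add atoms: none
Why: O-acylation of a primary allylic alcohol by an acid bromide, in which pyridine takes up HBr before it can ionise the electron-rich cinnamyl C–O bond and the E alkene is not involved.

Step 2
Reactants: 3 (E)-3-(3,4-dimethoxyphenyl)allyl 2-bromoacetate; 4 diphenyl phosphite
Product: 5 (E)-3-(3,4-dimethoxyphenyl)allyl 2-(diphenoxyphosphoryl)acetate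
Conditions: Et3N (1.3 equiv), CH2Cl2, 0 °C → rt
Reagents that add atoms: none
Why: Michaelis–Becker-type P-alkylation, in which the amine-activated H-phosphonate attacks the primary α-bromo ester through phosphorus (SN2); this is the standard entry to (diphenoxyphosphoryl)acetates and leaves the aryl P–O bonds and the cinnamyl ester untouched.

Step 3
Reactants: 5 (E)-3-(3,4-dimethoxyphenyl)allyl 2-(diphenoxyphosphoryl)acetate
Product: 8 (E)-3-(3,4-dimethoxyphenyl)allyl 2-(diphenoxyphosphoryl)acrylate, via Mannich base 6 (not isolated), via trimethylammonium iodide 7 (not isolated)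
Conditions: Me2N=CH2+ I− (1.0 equiv), Et3N (1.05 equiv), CH2Cl2, 0 °C → rt; MeI (5 equiv), rt; sat. aq NaHCO3/CH2Cl2, 0 °C, cold dilute citric acid wash; used at once
Reagents that add atoms: Eschenmoser's salt (N,N-dimethylmethyleneiminium iodide), C=[N+](C)C.[I-]; iodomethane, CI (its CH3 stays in 7 only and leaves with NMe3)
Why: Mannich aminomethylation of an active methylene with a preformed iminium salt, N-quaternisation and E1cB loss of NMe3 (classical α-methylenation), chosen because free formaldehyde would give a β-alkoxide that collapses by HWE olefination to the plain acrylate.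

Step 4
Reactants: 8 (E)-3-(3,4-dimethoxyphenyl)allyl 2-(diphenoxyphosphoryl)acrylate; 9 angelic acid ((Z)-2-methylbut-2-enoic acid); 10 acetaldehyde
Product: 13 Morinin L, via potassium angelate 11 (not isolated), via phosphonate carbanion 12 (not isolated)
Conditions: 9 (1.3 equiv), KHMDS (1.25 equiv), 18-crown-6 (1.3 equiv), THF, −78 °C; 10 (5 equiv, freshly distilled); slow addition of 8 in THF, −78 → −30 °C; pH 7 buffer quench
Reagents that add atoms: potassium bis(trimethylsilyl)amide, C[Si](C)(C)[N-][Si](C)(C)C.[K+] (gives only the K+ of 11 and 12; nothing of it remains in 13)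
Why: Proposed new method: the carboxylate oxygen of 11 adds reversibly to the unsubstituted CH2 terminus of the alkene of 8, which is activated by both P=O and C=O (carboxylate salts initiate anionic addition to methylenemalonates and cyanoacrylates, so the addition should be kinetically competent), and the resulting carbanion 12, the anion of an α-substituted (diaryloxyphosphoryl)acetate, is drained irreversibly by Horner–Wadsworth–Emmons olefination of 10. The closest known reaction types are the tandem conjugate addition/HWE sequence of 2-phosphonoacrylates with carbon, nitrogen, sulfur and alkoxide nucleophiles and the Z-selective HWE reaction of α-alkyl (diphenoxyphosphoryl)acetates (Ando variant) with aliphatic aldehydes; only the carboxylate donor is new. No ring is closed and no stereocentre is formed; the one new stereoelement, the central C2=C3 double bond, is controlled by the two electron-poor phenoxy groups on phosphorus, which make collapse of the kinetically preferred erythro adduct faster than its reversal, so that CH3 should end cis to the ester C=O (Z). β-Elimination of angelate from 12, which undermines a stepwise use of such a β-acyloxy phosphonate, is harmless here because it only returns 8 and 11, and low temperature favours the adduct side of this equilibrium. The chemoselectivity needed (12 must meet 10 and not a second molecule of 8) is secured by slow addition of 8 to 11 in excess 10. The angelate reacts only through its oxygen and is never acyl-activated, so it has no path to tiglate, and the E-cinnamyl ester sees no transition metal.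

**Compound list**
1 | (E)-3-(3,4-dimethoxyphenyl)prop-2-en-1-ol | OC/C=C/c1ccc(OC)c(OC)c1 | starting material
2 | bromoacetyl bromide | BrCC(=O)Br | starting material
3 | (E)-3-(3,4-dimethoxyphenyl)allyl 2-bromoacetate | BrCC(=O)OC/C=C/c1ccc(OC)c(OC)c1 | intermediate
4 | diphenyl phosphite | O=[PH](Oc1ccccc1)Oc1ccccc1 | starting material
5 | (E)-3-(3,4-dimethoxyphenyl)allyl 2-(diphenoxyphosphoryl)acetate | O=C(CP(=O)(Oc1ccccc1)Oc1ccccc1)OC/C=C/c1ccc(OC)c(OC)c1 | intermediate
6 | (E)-3-(3,4-dimethoxyphenyl)allyl 3-(dimethylamino)-2-(diphenoxyphosphoryl)propanoate (racemic, not isolated) | CN(C)CC(C(=O)OC/C=C/c1ccc(OC)c(OC)c1)P(=O)(Oc1ccccc1)Oc1ccccc1 | intermediate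
7 | 3-{[(E)-3-(3,4-dimethoxyphenyl)allyl]oxy}-2-(diphenoxyphosphoryl)-N,N,N-trimethyl-3-oxopropan-1-aminium iodide (racemic, not isolated) | C[N+](C)(C)CC(C(=O)OC/C=C/c1ccc(OC)c(OC)c1)P(=O)(Oc1ccccc1)Oc1ccccc1.[I-] | intermediate
8 | (E)-3-(3,4-dimethoxyphenyl)allyl 2-(diphenoxyphosphoryl)acrylate | C=C(C(=O)OC/C=C/c1ccc(OC)c(OC)c1)P(=O)(Oc1ccccc1)Oc1ccccc1 | intermediate
9 | angelic acid, (Z)-2-methylbut-2-enoic acid | C/C=C(/C)C(=O)O | starting material
10 | acetaldehyde | CC=O | starting material
11 | potassium (Z)-2-methylbut-2-enoate (not isolated) | C/C=C(/C)C(=O)[O-].[K+] | intermediate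
12 | potassium 1-{[(E)-3-(3,4-dimethoxyphenyl)allyl]oxy}-2-(diphenoxyphosphoryl)-3-{[(Z)-2-methylbut-2-enoyl]oxy}-1-oxopropan-2-ide (not isolated) | C/C=C(/C)C(=O)OC[C-](C(=O)OC/C=C/c1ccc(OC)c(OC)c1)P(=O)(Oc1ccccc1)Oc1ccccc1.[K+] | intermediate
13 | Morinin L, (E)-3-(3,4-dimethoxyphenyl)allyl (Z)-2-({[(Z)-2-methylbut-2-enoyl]oxy}methyl)but-2-enoate | C/C=C(/C)C(=O)OC/C(=C/C)C(=O)OC/C=C/c1ccc(OC)c(OC)c1 | target

**Totals**
Total step count: 4.
Longest linear sequence: 4 (1 → 3 → 5 → 8 → 13).

**Steps most likely to fail**

Step 4 (Proposed new method). Possible failures are: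
- anionic oligomerisation of the acceptor;
- too low a stationary concentration of the carbanion;
- erosion of the Z selectivity;
- O→O migration of the angeloyl group in the β-alkoxide before P–O closure.

The fallback sets out from 1 and comes back at 13; it forms the central alkene by syn-hydrometalation of an alkyne instead of olefination. Compound 1 is esterified with but-2-ynoic acid (DCC, cat. DMAP, CH2Cl2, 0 °C) to (E)-3-(3,4-dimethoxyphenyl)allyl but-2-ynoate F1. Conjugate syn-hydroalumination (DIBAL-H/HMPA or DIBAL-H/NMO, THF, 0 °C) places H on C3 and Al on C2 on the same side and gives (E)-3-(3,4-dimethoxyphenyl)allyl (E)-2-(diisobutylalumanyl)but-2-enoate F2. Capture with monomeric formaldehyde and hydrolysis gives (E)-3-(3,4-dimethoxyphenyl)allyl (Z)-2-(hydroxymethyl)but-2-enoate F3. This alcohol is acylated, without a nucleophilic catalyst (toluene, 80 °C), by (Z)-2-methylbut-2-enoic 2,4,6-trichlorobenzoic anhydride F4. F4 is made from 9 with 2,4,6-trichlorobenzoyl chloride and Et3N (Yamaguchi-type mixed anhydride, the non-isomerising way to angelates). The product is 13.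

Step 3. Possible failures are double aminomethylation, re-addition of amine or water to the very electrophilic alkene, and oligomerisation on concentration or on silica. The fallback sets out from 5 and comes back at 8; it replaces the Mannich route by a selenoxide elimination. Compound 5 is C-methylated (NaH, MeI, THF/DMSO) to (E)-3-(3,4-dimethoxyphenyl)allyl 2-(diphenoxyphosphoryl)propanoate F5. Its sodium anion is selenenylated (PhSeCl, THF, −78 °C) to (E)-3-(3,4-dimethoxyphenyl)allyl 2-(diphenoxyphosphoryl)-2-(phenylselanyl)propanoate F6. H2O2 (CH2Cl2, 0 °C) gives (E)-3-(3,4-dimethoxyphenyl)allyl 2-(diphenoxyphosphoryl)-2-(phenylseleninyl)propanoate F7. F7 undergoes syn-elimination towards its only β-hydrogens, those of the CH3 group, under neutral, amine-free conditions to give 8.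

Step 2. Possible failures are N-alkylation of triethylamine by the bromoacetate, halophilic attack, and phenoxide exchange at phosphorus on the valuable cinnamyl ester. The fallback sets out from 4, takes up 1 in its last operation and comes back at 5, so that 2 and 3 are bypassed. The P–C bond is made first on a robust ester, and the cinnamyl ester is closed afterwards as an acyl–O bond. Compound 4 is alkylated with tert-butyl bromoacetate (Et3N, CH2Cl2) to tert-butyl 2-(diphenoxyphosphoryl)acetate F8. TFA/CH2Cl2 gives 2-(diphenoxyphosphoryl)acetic acid F9. Carbodiimide coupling with 1 (EDC·HCl, cat. DMAP, CH2Cl2, 0 °C; Steglich esterification) gives 5.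

**Further compounds**
F1 | step 4 | (E)-3-(3,4-dimethoxyphenyl)allyl but-2-ynoate | CC#CC(=O)OC/C=C/c1ccc(OC)c(OC)c1
F2 | step 4 | (E)-3-(3,4-dimethoxyphenyl)allyl (E)-2-(diisobutylalumanyl)but-2-enoate | C/C=C(/[Al](CC(C)C)CC(C)C)C(=O)OC/C=C/c1ccc(OC)c(OC)c1
F3 | step 4 | (E)-3-(3,4-dimethoxyphenyl)allyl (Z)-2-(hydroxymethyl)but-2-enoate | C/C=C(/CO)C(=O)OC/C=C/c1ccc(OC)c(OC)c1
F4 | step 4 | (Z)-2-methylbut-2-enoic 2,4,6-trichlorobenzoic anhydride | C/C=C(/C)C(=O)OC(=O)c1c(Cl)cc(Cl)cc1Cl
F5 | step 3 | (E)-3-(3,4-dimethoxyphenyl)allyl 2-(diphenoxyphosphoryl)propanoate (racemic) | CC(C(=O)OC/C=C/c1ccc(OC)c(OC)c1)P(=O)(Oc1ccccc1)Oc1ccccc1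
F6 | step 3 | (E)-3-(3,4-dimethoxyphenyl)allyl 2-(diphenoxyphosphoryl)-2-(phenylselanyl)propanoate (racemic) | CC([Se]c1ccccc1)(C(=O)OC/C=C/c1ccc(OC)c(OC)c1)P(=O)(Oc1ccccc1)Oc1ccccc1
F7 | step 3 | (E)-3-(3,4-dimethoxyphenyl)allyl 2-(diphenoxyphosphoryl)-2-(phenylseleninyl)propanoate (mixture of diastereomers) | CC([Se](=O)c1ccccc1)(C(=O)OC/C=C/c1ccc(OC)c(OC)c1)P(=O)(Oc1ccccc1)Oc1ccccc1
F8 | step 2 | tert-butyl 2-(diphenoxyphosphoryl)acetate | CC(C)(C)OC(=O)CP(=O)(Oc1ccccc1)Oc1ccccc1
F9 | step 2 | 2-(diphenoxyphosphoryl)acetic acid | OC(=O)CP(=O)(Oc1ccccc1)Oc1ccccc1
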